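**Plan**

1. Retrosynthesis: the two acids come from methyl esters; C8=C17 is cut to a C8 ketone, C13=C14 to a C13 ketone, C9–C11 to an enol silane plus methyl vinyl ketone, and C4–C19 to an ester enolate plus MeI. Ring A is then opened at C1–C10, and the chain is cut at C3–C4 (epoxide opening) and C4–C5 (Claisen shift).
2. Forward: ring B is there from the start (2-methylcyclohex-2-enone = C5–C10 and C20). CBS reduction and Johnson–Claisen rearrangement set C5 and attach C4/C18; (R)-epibromohydrin brings C1–C3 with the C2 oxygen; allylic oxidation makes the C8 enone; ring A is closed last.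
3. Key event: a reductive radical conjugate cyclisation C1→C10 with O-silyl trapping. In one operation it should give the quaternary C10, the cis ring fusion and a regiodefined C8–C9 enol silane.
4. Enabling feature: C8, the exocyclic-methylene carbon of ring B, is a masked ketone, so C10 is the β-carbon of a C8(=O)–C9=C10 enone. The C2 oxygen of ring A sits β to C1, which allows a C1 radical but no C1 carbanion, and the enolate left at C9 is exactly where the side chain must go.
5. Stereochemistry: C5 from the CBS reduction, relayed by the suprafacial Claisen shift; C2 from the chiral pool; C10 from the tether (cis fusion); C9 and C4 from attack on the convex β face of the cis-decalin; 13E from the olefination.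

Key step: step 5

Remark: the SMILES is read as (2S,4R,5S,9S,10R), a cis-fused decalin with H5, the C10 methyl, the C2 hydroxyl, the C4 methyl and the C9 side chain on one face (β) and the C4 carboxyl on the other (α); labdane numbering is used (ring A = C1–C5 and C10, ring B = C5–C10, side chain C11–C16, C17 = exocyclic methylene carbon, C18 = carboxyl carbon on C4, C19 = methyl on C4, C20 = methyl on C10; TBS = tert-butyldimethylsilyl).

**Route**

Step 1
Reactants: 1 2-methylcyclohex-2-en-1-one
Product: 2 (1R)-2-methylcyclohex-2-en-1-ol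
Conditions: (S)-1-methyl-3,3-diphenyltetrahydro-1H,3H-pyrrolo[1,2-c][1,3,2]oxazaborole (0.1 equiv), BH3·SMe2, THF, −20 °C; MeOH quench
Reagents that add atoms: none
Why: Corey–Bakshi–Shibata reduction, in which the (S)-oxazaborolidine binds the ketone with the alkenyl arm (C10) as the large group and delivers hydride to the face that gives the (R)-carbinol at C9, whose C–O bond later dictates the configuration of C5.

Step 2
Reactants: 2 (1R)-2-methylcyclohex-2-en-1-ol; 3 trimethyl orthoacetate
Product: 5 methyl 2-[(1R)-2-methylcyclohex-2-en-1-yl]acetate, via ketene acetal 4 (not isolated)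
Conditions: EtCO2H (cat.), xylene, 135 °C, MeOH distilled off
Reagents that add atoms: none
Why: Johnson–Claisen rearrangement, in which the ketene acetal formed by exchange with the orthoester undergoes a suprafacial [3,3] shift, so that C4 bonds to C5 on the face the C9 oxygen leaves, which fixes C5 as (R) and moves the alkene to C9=C10.

Step 3
Reactants: 5 methyl 2-[(1R)-2-methylcyclohex-2-en-1-yl]acetate; 6 (R)-epibromohydrin
Product: 8 methyl (4R)-5-bromo-4-[(tert-butyldimethylsilyl)oxy]-2-[(1R)-2-methylcyclohex-2-en-1-yl]pentanoate (both C2 epimers of the pentanoate), via bromohydrin 7 (not isolated)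
Conditions: LiN(i-Pr)2, THF, −78 °C; Et2AlCl; 6, −78 → −30 °C; then TBSOTf, 2,6-lutidine, −78 → 0 °C
Reagents that add atoms: tert-butyldimethylsilyl trifluoromethanesulfonate, CC(C)(C)[Si](C)(C)OS(=O)(=O)C(F)(F)F
Why: Epoxide opening by an aluminium ester enolate (SN2 at the CH2 terminus of the Lewis acid-bound epoxide) forms C3–C4 without touching the epoxide stereocentre, which becomes (R)-configured C2 with its oxygen and leaves C1 as the CH2Br radical precursor, while silylation in the same flask forestalls lactonisation and the new C4 centre arises as a mixture that step 6 erases.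

Step 4
Reactants: 8 methyl (4R)-5-bromo-4-[(tert-butyldimethylsilyl)oxy]-2-[(1R)-2-methylcyclohex-2-en-1-yl]pentanoate
Product: 9 methyl (4R)-5-bromo-4-[(tert-butyldimethylsilyl)oxy]-2-[(1R)-2-methyl-4-oxocyclohex-2-en-1-yl]pentanoate (both C2 epimers of the pentanoate)
Conditions: Rh2(C6H10NO)4 (dirhodium tetrakis(caprolactamate), 1 mol %), t-BuOOH (70% in water), K2CO3, CH2Cl2, rt
Reagents that add atoms: tert-butyl hydroperoxide, CC(C)(C)OO
Why: Radical allylic oxidation of the Kharasch–Sosnovsky type (hydrogen abstraction, mixed peroxide, loss of t-BuOH) should take place at C8, the unhindered secondary CH2 next to the alkene CH (C9), to give the C8(=O)–C9=C10 enone, because the tertiary C5–H is shielded by the branched C4 substituent, and the bromide, silyl ether and ester are inert to it.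

Step 5
Reactants: 9 methyl (4R)-5-bromo-4-[(tert-butyldimethylsilyl)oxy]-2-[(1R)-2-methyl-4-oxocyclohex-2-en-1-yl]pentanoate
Product: 10 methyl 2β-(tert-butyldimethylsilyloxy)-8-(triethylsilyloxy)-11,12,13,14,15,16,17,19-octanor-5β-labd-8-en-18-oate (cis-fused bicycle; C8(OSiEt3)=C9; 10β-CH3; both C4 epimers)
Conditions: NiCl2(MeOCH2CH2OMe) (10 mol %), 2,9-dimethyl-1,10-phenanthroline (10 mol %), Mn powder, Et3SiCl, DMF, 40 °C
Reagents that add atoms: chlorotriethylsilane, CC[Si](Cl)(CC)CC
Why: Zerovalent nickel (from the nickel dichloride, the phenanthroline and Mn) abstracts bromine from C1 to give a primary radical that carries the C2 silyloxy group in the β position, where a radical, unlike a carbanion or an organozinc, cannot eliminate; this radical adds to C10, the β-carbon of the ring B enone activated by Et3SiCl, and the resulting oxyallyl species is reduced and O-silylated to the C8–C9 enol silane. The closest known reaction types are the nickel-catalysed reductive conjugate addition of alkyl halides to enones with chlorosilane trapping and the Giese cyclisation of ω-haloalkyl cyclohexenones. Ring A (C1–C2–C3–C4–C5–C10) is closed in the 6-exo-trig mode by formation of the C1–C10 bond. The only new stereocentre, quaternary C10, is controlled by the tether anchored at C5: C1 can reach C10 only on the face that carries C4, by axial attack with the C5 substituent equatorial, which gives the cis ring fusion (C20 and H5 on the same face), while C2 and C5 are carried through unchanged and C4 stays unassigned until step 6. The step needs cyclisation to win over premature reduction of the radical and over 1,5-hydrogen transfer from C5–H, and it needs a regiodefined enolate equivalent; the first is served by the four-atom tether and the polarity match between a nucleophilic alkyl radical and the silyl-activated enone, the second by the O-silylation in the flask, which fixes the enol silane toward C9.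

Step 6
Reactants: 10 methyl 2β-(tert-butyldimethylsilyloxy)-8-(triethylsilyloxy)-11,12,13,14,15,16,17,19-octanor-5β-labd-8-en-18-oate
Product: 11 methyl 2β-(tert-butyldimethylsilyloxy)-8-(triethylsilyloxy)-11,12,13,14,15,16,17-heptanor-5β-labd-8-en-18-oate (4β-CH3; 4α-CO2Me)
Conditions: LiN(i-Pr)2, THF, −78 → −40 °C; MeI, DMPU, −78 → −20 °C
Reagents that add atoms: iodomethane, CI
Why: Ester enolate alkylation in which both C4 epimers converge on one exocyclic enolate and MeI should attack its convex β face (equatorial attack, the α face being the concave side under which ring B is folded), placing the new methyl C19 β and the ester C18 α, while the enol silane survives the amide base.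

Step 7
Reactants: 11 methyl 2β-(tert-butyldimethylsilyloxy)-8-(triethylsilyloxy)-11,12,13,14,15,16,17-heptanor-5β-labd-8-en-18-oate; 12 methyl vinyl ketone
Product: 13 methyl 2β-(tert-butyldimethylsilyloxy)-8,13-dioxo-14,15,17-trinor-5β-labdan-18-oate
Conditions: TiCl4, CH2Cl2, −78 °C; aq. NaHCO3
Reagents that add atoms: none
Why: Mukaiyama–Michael addition in which the regiodefined enol silane can react only through C9 and should attack the TiCl4-activated enone from the convex β face (anti to ring A), giving the 9β side chain with 9α-H, which is also the more stable epimer next to the C8 ketone.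

Step 8
Reactants: 13 methyl 2β-(tert-butyldimethylsilyloxy)-8,13-dioxo-14,15,17-trinor-5β-labdan-18-oate; 14 trimethyl phosphonoacetate
Product: 15 dimethyl (13E)-2β-(tert-butyldimethylsilyloxy)-8-oxo-17-nor-5β-labd-13-ene-15,18-dioate
Conditions: NaH, THF, 0 °C → rt
Reagents that add atoms: none
Why: Horner–Wadsworth–Emmons olefination in which the phosphonate anion should react with the unhindered C13 methyl ketone and not with the C8 ketone flanked by the branched C9 and quaternary C10, the reversible addition favouring the (E)-trisubstituted enoate, with any Z isomer to be removed by chromatography.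

Step 9
Reactants: 15 dimethyl (13E)-2β-(tert-butyldimethylsilyloxy)-8-oxo-17-nor-5β-labd-13-ene-15,18-dioate
Product: 16 dimethyl 2β-(tert-butyldimethylsilyloxy)-5β-labda-8(17),13E-diene-15,18-dioate
Conditions: Zn, CH2Br2, TiCl4, THF–CH2Cl2, 0 °C → rt
Reagents that add atoms: dibromomethane, BrCBr
Why: Lombardo methylenation, whose non-basic gem-dimetallic reagent should convert the hindered, enolisable C8 ketone into the exocyclic alkene without epimerising C9 and without touching the esters or the enoate.

Step 10
Reactants: 16 dimethyl 2β-(tert-butyldimethylsilyloxy)-5β-labda-8(17),13E-diene-15,18-dioate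
Product: 17 dimethyl 2β-hydroxy-5β-labda-8(17),13E-diene-15,18-dioate
Conditions: HF·pyridine, THF, 0 °C → rt
Reagents that add atoms: none
Why: Fluoride-driven desilylation (Si–F bond formation) frees the 2β-hydroxyl, which is trans to the C4 ester and so cannot lactonise, under conditions too weakly acidic to move the C8(17) alkene.

Step 11
Reactants: 17 dimethyl 2β-hydroxy-5β-labda-8(17),13E-diene-15,18-dioate
Product: 19 (2S,4R,5S,9S,10R)-2-hydroxylabda-8(17),13E-diene-15,18-dioic acid (CNP0086784.2), via mono-acid 18 (not isolated)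
Conditions: LiOH, THF–MeOH–H2O, rt; solvent removed; then n-PrSLi, HMPA, rt; aq. HCl
Reagents that add atoms: lithium hydroxide, [Li+].[OH-]
Why: Saponification cleaves the unhindered enoate ester, whose carboxylate is then safe from thiolate conjugate addition, and the axial neopentyl-type C4 ester, which resists hydroxide, should fall to SN2 demethylation by the thiolate, no stereocentre being affected.

**Compound list**

1 | 2-methylcyclohex-2-en-1-one | CC1=CCCCC1=O | starting material
2 | (1R)-2-methylcyclohex-2-en-1-ol | CC1=CCCC[C@H]1O | intermediate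
3 | trimethyl orthoacetate (1,1,1-trimethoxyethane) | CC(OC)(OC)OC | starting material
4 | 1-methoxy-1-{[(1R)-2-methylcyclohex-2-en-1-yl]oxy}ethene (ketene acetal, not isolated) | CC1=CCCC[C@H]1OC(=C)OC | intermediate
5 | methyl 2-[(1R)-2-methylcyclohex-2-en-1-yl]acetate | COC(=O)C[C@H]1CCCC=C1C | intermediate
6 | (R)-epibromohydrin, (2R)-2-(bromomethyl)oxirane | BrC[C@H]1CO1 | starting material
7 | methyl (4R)-5-bromo-4-hydroxy-2-[(1R)-2-methylcyclohex-2-en-1-yl]pentanoate (both C2 epimers; formed as its aluminium alkoxide, not isolated) | COC(=O)C(C[C@@H](O)CBr)[C@H]1CCCC=C1C | intermediate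
8 | methyl (4R)-5-bromo-4-[(tert-butyldimethylsilyl)oxy]-2-[(1R)-2-methylcyclohex-2-en-1-yl]pentanoate (both C2 epimers) | COC(=O)C(C[C@@H](O[Si](C)(C)C(C)(C)C)CBr)[C@H]1CCCC=C1C | intermediate
9 | methyl (4R)-5-bromo-4-[(tert-butyldimethylsilyl)oxy]-2-[(1R)-2-methyl-4-oxocyclohex-2-en-1-yl]pentanoate (both C2 epimers) | COC(=O)C(C[C@@H](O[Si](C)(C)C(C)(C)C)CBr)[C@H]1CCC(=O)C=C1C | intermediate
10 | methyl 2β-(tert-butyldimethylsilyloxy)-8-(triethylsilyloxy)-11,12,13,14,15,16,17,19-octanor-5β-labd-8-en-18-oate (cis-fused; 10β-CH3; both C4 epimers) | CC[Si](CC)(CC)OC1=C[C@@]2(C)C[C@H](O[Si](C)(C)C(C)(C)C)CC(C(=O)OC)[C@H]2CC1 | intermediate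
11 | methyl 2β-(tert-butyldimethylsilyloxy)-8-(triethylsilyloxy)-11,12,13,14,15,16,17-heptanor-5β-labd-8-en-18-oate (4β-CH3, 4α-CO2Me) | CC[Si](CC)(CC)OC1=C[C@@]2(C)C[C@H](O[Si](C)(C)C(C)(C)C)C[C@@](C)(C(=O)OC)[C@H]2CC1 | intermediate
12 | methyl vinyl ketone (but-3-en-2-one) | C=CC(C)=O | starting material
13 | methyl 2β-(tert-butyldimethylsilyloxy)-8,13-dioxo-14,15,17-trinor-5β-labdan-18-oate | O=C1CC[C@H]2[C@](C)(C[C@H](O[Si](C)(C)C(C)(C)C)C[C@@]2(C)C(=O)OC)[C@H]1CCC(C)=O | intermediate
14 | trimethyl phosphonoacetate | COC(=O)CP(=O)(OC)OC | starting material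
15 | dimethyl (13E)-2β-(tert-butyldimethylsilyloxy)-8-oxo-17-nor-5β-labd-13-ene-15,18-dioate | O=C1CC[C@H]2[C@](C)(C[C@H](O[Si](C)(C)C(C)(C)C)C[C@@]2(C)C(=O)OC)[C@H]1CC/C(C)=C/C(=O)OC | intermediate
16 | dimethyl 2β-(tert-butyldimethylsilyloxy)-5β-labda-8(17),13E-diene-15,18-dioate | C=C1CC[C@H]2[C@](C)(C[C@H](O[Si](C)(C)C(C)(C)C)C[C@@]2(C)C(=O)OC)[C@H]1CC/C(C)=C/C(=O)OC | intermediate
17 | dimethyl 2β-hydroxy-5β-labda-8(17),13E-diene-15,18-dioate | C=C1CC[C@H]2[C@](C)(C[C@H](O)C[C@@]2(C)C(=O)OC)[C@H]1CC/C(C)=C/C(=O)OC | intermediate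
18 | (13E)-2β-hydroxy-18-methoxy-18-oxo-5β-labda-8(17),13-dien-15-oic acid (mono-acid, not isolated) | C=C1CC[C@H]2[C@](C)(C[C@H](O)C[C@@]2(C)C(=O)OC)[C@H]1CC/C(C)=C/C(=O)O | intermediate
19 | (2S,4R,5S,9S,10R)-2-hydroxylabda-8(17),13E-diene-15,18-dioic acid (CNP0086784.2; cis A/B fusion) | C=C1CC[C@H]2[C@](C)(C[C@H](O)C[C@@]2(C)C(=O)O)[C@H]1CC/C(C)=C/C(=O)O | target

Total step count: 11
Longest linear sequence: 11 steps (1 → 19)

**Steps most likely to fail**

1. Step 5 (key step). What may go wrong: reduction of the C1 radical before it cyclises, 1,5-hydrogen transfer from C5–H to the C1 radical, or slow turnover of nickel at the β,β-disubstituted enone. The fallback sets out from 9 and comes back to the route at 16; it attaches the side chain to C9 before ring closure and closes ring A by a tin hydride chain reaction, so that no enolate has to be trapped. Iodination of 9 at C9 (I2, pyridine, CH2Cl2) gives the α-iodoenone F1. Suzuki–Miyaura coupling of F1 with the 9-BBN adduct of 2-methyl-2-vinyl-1,3-dioxolane ([1,1'-bis(diphenylphosphino)ferrocene]palladium dichloride, AsPh3, Cs2CO3, DMF–THF–H2O) gives the C9-alkylated enone F2. Bu3SnH and AIBN (slow addition, benzene, 80 °C) close ring A by 6-exo-trig Giese cyclisation, and NaOMe in MeOH equilibrates C9 to the cis-fused 9β-alkyl ketone F3. Lombardo methylenation as in step 9 gives the exocyclic alkene F4, enolate methylation as in step 6 gives the C4-quaternary ester F5, and pyridinium p-toluenesulfonate in wet acetone frees the methyl ketone F6. The olefination of step 8 applied to F6 gives 16.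

2. Step 3. What may go wrong: transfer of chloride or ethyl from aluminium to the epoxide, closure of the bromohydrin alkoxide to a new epoxide, or lactonisation onto the ester before silylation. The fallback sets out from 5 and comes back at 8; it makes C3–C4 by direct SN2 displacement instead of epoxide opening. (R)-Glycidol and Tf2O (2,6-lutidine, CH2Cl2, −78 °C) give (S)-glycidyl triflate F7. The lithium enolate of 5 (LiN(i-Pr)2, THF, −78 °C) displaces the triflate to give the epoxy ester F8, whose oxirane carbons are C1 and C2. MgBr2·OEt2 opens the epoxide at C1 to bromohydrin 7, which is silylated at once (TBSOTf, 2,6-lutidine) to 8.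

3. Step 8. What may go wrong: base-induced aldol closure between the C13 methyl ketone and the C8 ketone of the 1,5-diketone, and incomplete E selectivity. The fallback sets out from 11 and comes back at 16; it builds the enoate by carbometalation of an alkyne, with no 1,5-diketone on the way. MeLi converts enol silane 11 into its lithium enolate, which is alkylated at C9 with (4-iodobut-1-yn-1-yl)trimethylsilane (THF–DMPU) to the alkynyl ketone F9. Lombardo methylenation gives the exocyclic alkene F10, and K2CO3 in MeOH removes the alkynyl silyl group to give the terminal alkyne F11. Negishi carboalumination (Me3Al, (C5H5)2ZrCl2 cat., CH2Cl2) followed by ClCO2Me should give 16 as the (E)-enoate by syn addition.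

**Further compounds**

F1 | step 5 | methyl (4R)-5-bromo-4-[(tert-butyldimethylsilyl)oxy]-2-[(1R)-3-iodo-2-methyl-4-oxocyclohex-2-en-1-yl]pentanoate (both C2 epimers) | COC(=O)C(C[C@@H](O[Si](C)(C)C(C)(C)C)CBr)[C@H]1CCC(=O)C(I)=C1C
F2 | step 5 | methyl (4R)-5-bromo-4-[(tert-butyldimethylsilyl)oxy]-2-{(1R)-2-methyl-3-[2-(2-methyl-1,3-dioxolan-2-yl)ethyl]-4-oxocyclohex-2-en-1-yl}pentanoate (both C2 epimers) | COC(=O)C(C[C@@H](O[Si](C)(C)C(C)(C)C)CBr)[C@H]1CCC(=O)C(CCC2(C)OCCO2)=C1C
F3 | step 5 | methyl 2β-(tert-butyldimethylsilyloxy)-13,13-ethylenedioxy-8-oxo-14,15,17,19-tetranor-5β-labdan-18-oate (both C4 epimers) | O=C1CC[C@H]2[C@](C)(C[C@H](O[Si](C)(C)C(C)(C)C)CC2C(=O)OC)[C@H]1CCC3(C)OCCO3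
F4 | step 5 | methyl 2β-(tert-butyldimethylsilyloxy)-13,13-ethylenedioxy-14,15,19-trinor-5β-labd-8(17)-en-18-oate (both C4 epimers) | C=C1CC[C@H]2[C@](C)(C[C@H](O[Si](C)(C)C(C)(C)C)CC2C(=O)OC)[C@H]1CCC3(C)OCCO3
F5 | step 5 | methyl 2β-(tert-butyldimethylsilyloxy)-13,13-ethylenedioxy-14,15-dinor-5β-labd-8(17)-en-18-oate | C=C1CC[C@H]2[C@](C)(C[C@H](O[Si](C)(C)C(C)(C)C)C[C@@]2(C)C(=O)OC)[C@H]1CCC3(C)OCCO3
F6 | step 5 | methyl 2β-(tert-butyldimethylsilyloxy)-13-oxo-14,15-dinor-5β-labd-8(17)-en-18-oate | C=C1CC[C@H]2[C@](C)(C[C@H](O[Si](C)(C)C(C)(C)C)C[C@@]2(C)C(=O)OC)[C@H]1CCC(C)=O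
F7 | step 3 | [(2S)-oxiran-2-yl]methyl trifluoromethanesulfonate ((S)-glycidyl triflate) | FC(F)(F)S(=O)(=O)OC[C@@H]1CO1
F8 | step 3 | methyl 2-[(1R)-2-methylcyclohex-2-en-1-yl]-3-[(2R)-oxiran-2-yl]propanoate (both C2 epimers) | COC(=O)C(C[C@@H]1CO1)[C@H]2CCCC=C2C
F9 | step 8 | methyl 2β-(tert-butyldimethylsilyloxy)-8-oxo-14-(trimethylsilyl)-15,16,17-trinor-5β-labd-13-yn-18-oate | O=C1CC[C@H]2[C@](C)(C[C@H](O[Si](C)(C)C(C)(C)C)C[C@@]2(C)C(=O)OC)[C@H]1CCC#C[Si](C)(C)C
F10 | step 8 | methyl 2β-(tert-butyldimethylsilyloxy)-14-(trimethylsilyl)-15,16-dinor-5β-labd-8(17)-en-13-yn-18-oate | C=C1CC[C@H]2[C@](C)(C[C@H](O[Si](C)(C)C(C)(C)C)C[C@@]2(C)C(=O)OC)[C@H]1CCC#C[Si](C)(C)C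
F11 | step 8 | methyl 2β-(tert-butyldimethylsilyloxy)-15,16-dinor-5β-labd-8(17)-en-13-yn-18-oate | C=C1CC[C@H]2[C@](C)(C[C@H](O[Si](C)(C)C(C)(C)C)C[C@@]2(C)C(=O)OC)[C@H]1CCC#C
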